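**Plan**

- Retrosynthetic cuts, in order: the two gallate ester C–O bonds at C3 and C3'; ring F at C3'–C4' (as a C3'=C4' alkene); the benzylic C2'–O1' ether bond; the C4a'–C4' bond (formyl carbon on ring D); the interflavan C4–C6' bond, which leads back to epicatechin and phloroglucinol.
- Feature used: ring F has an unsubstituted C4', and its O1' sits on the ring D carbon para to C6'. A vinyl group at C4a' and a 1-arylallyl ether on that para oxygen therefore leave only C3'=C4' to close, and only the 4→6 skeleton can result.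
- Forward order: rings A, C and B come from epicatechin; ring D is added at C4 as phloroglucinol; C4' is added by formylation; ring E with C2' and C3' arrives as the allyl ether; ring F closes by metathesis; C3' is oxygenated, both 3-hydroxyls are galloylated, and all benzyl groups are removed.
- Stereochemistry: C2 and C3 come from (−)-epicatechin; C4 from attack anti to the C3 silyl ether (4β); C2' from the iridium–phosphoramidite catalyst; C3' from LiBH(s-Bu)3 reduction of the 3'-ketone anti to ring E.

Key step: step 13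

Remark: 3,4-bis(benzyloxy)benzaldehyde and 3,4,5-tris(benzyloxy)benzoic acid are taken as purchased. Ligand L is O,O'-(S)-1,1'-binaphthyl-2,2'-diyl N,N-bis[(S)-1-phenylethyl]phosphoramidite, and its (Sa,S,S) form is assumed to induce the (S) configuration at the ether carbon, as it does for cinnamyl carbonates and phenoxides.

**Route**

Step 1
Reactants: 1 (−)-epicatechin
Product: 2 5,7,3',4'-tetra-O-benzyl-(−)-epicatechin
Conditions: BnBr (4.4 equiv), K2CO3, DMF, 0 °C to rt
Reagents that add atoms: benzyl bromide, BrCc1ccccc1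
Why: Williamson etherification in which K2CO3 ionises only the four phenols, so the secondary 3-OH stays free and the mild conditions should leave C2 and C3 untouched.

Step 2
Reactants: 2 5,7,3',4'-tetra-O-benzyl-(−)-epicatechin
Product: 3 4β-(2-ethoxyethoxy)-5,7,3',4'-tetra-O-benzylepicatechin
Conditions: DDQ (2 equiv), 2-ethoxyethanol (5 equiv), CH2Cl2, rt
Reagents that add atoms: 2-ethoxyethanol, CCOCCO
Why: DDQ benzylic oxidation abstracts hydride from C4 to give a cation stabilised by ring A, which the alcohol should trap anti to the C3 hydroxyl and ring B, so the (temporary) C4 centre is 4β (3,4-trans).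

Step 3
Reactants: 3 4β-(2-ethoxyethoxy)-5,7,3',4'-tetra-O-benzylepicatechin
Product: 4 3-O-tert-butyldimethylsilyl ether of 3
Conditions: TBSCl, imidazole, DMF, rt to 40 °C
Reagents that add atoms: tert-butyldimethylsilyl chloride, CC(C)(C)[Si](C)(C)Cl
Why: Imidazole-promoted silylation of the only free hydroxyl proceeds under non-acidic conditions that should not ionise the C4 ether, and it masks C3–OH for all steps up to the esterification.

Step 4
Reactants: 4 3-O-TBS-4β-(2-ethoxyethoxy)-tetra-O-benzylepicatechin; 5 phloroglucinol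
Product: 6 3-O-TBS-5,7,3',4'-tetra-O-benzylepicatechin-(4β→2)-phloroglucinol
Conditions: 5 (5 equiv), TMSOTf (0.5 equiv), THF/CH2Cl2, −40 °C; then aq. NaHCO3
Reagents that add atoms: none
Why: Friedel–Crafts arylation in which TMSOTf ionises the C4 ether and the threefold-symmetric, strongly nucleophilic phloroglucinol (in excess) captures the cation at any of its equivalent carbons, anti to the C3 silyl ether and ring B, which sets C4 as 4β (3,4-trans).

Step 5
Reactants: 6 3-O-TBS-tetra-O-benzylepicatechin-(4β→2)-phloroglucinol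
Product: 8 ring D aldehyde with a 3-formyl-2,4,6-trihydroxyphenyl group at C4β, via iminium chloride 7 (not isolated)
Conditions: (chloromethylene)dimethyliminium chloride (1.2 equiv), MeCN, 0 °C to rt; then aq. NaOAc, rt
Reagents that add atoms: (chloromethylene)dimethyliminium chloride, ClC=[N+](C)C.[Cl-]; water, O
Why: Vilsmeier–Haack formylation should pick the free triphenol ring D, which is far more nucleophilic than the benzylated rings, and its two open positions are equivalent by rotation about the C4–aryl bond, so a single aldehyde (the future C4') is expected.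

Step 6
Reactants: 8 ring D aldehyde (3-formyl-2,4,6-trihydroxyphenyl at C4β)
Product: 9 7'-O-benzyl ether of 8 (ring D = 6-benzyloxy-3-formyl-2,4-dihydroxyphenyl)
Conditions: BnBr (1.05 equiv), KHCO3 (1.2 equiv), DMF, rt to 40 °C
Reagents that add atoms: benzyl bromide, BrCc1ccccc1
Why: Regioselective Williamson etherification in which the weak base should ionise first the hydroxyl para to the formyl group, the most acidic one and not held in a hydrogen bond to the carbonyl, as in the 4-O-alkylation of 2,4-dihydroxy- and 2,4,6-trihydroxybenzaldehydes.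

Step 7
Reactants: 10 3,4-bis(benzyloxy)benzaldehyde
Product: 11 ethyl (E)-3-[3,4-bis(benzyloxy)phenyl]prop-2-enoate
Conditions: Ph3P=CHCO2Et, toluene, 80 °C
Reagents that add atoms: ethyl (triphenylphosphoranylidene)acetate, CCOC(=O)C=P(c1ccccc1)(c1ccccc1)c1ccccc1
Why: Wittig olefination with a stabilised ylide is expected to give the E cinnamate.

Step 8
Reactants: 11 ethyl (E)-3-[3,4-bis(benzyloxy)phenyl]prop-2-enoate
Product: 12 (E)-3-[3,4-bis(benzyloxy)phenyl]prop-2-en-1-ol
Conditions: i-Bu2AlH (2.2 equiv), CH2Cl2, −78 °C; aq. KNaC4H4O6 (potassium sodium tartrate)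
Reagents that add atoms: none
Why: 1,2-Reduction of the conjugated ester by i-Bu2AlH at low temperature should give the allylic alcohol without touching the alkene or the benzyl ethers.

Step 9
Reactants: 12 (E)-3-[3,4-bis(benzyloxy)phenyl]prop-2-en-1-ol
Product: 13 (E)-3-[3,4-bis(benzyloxy)phenyl]allyl methyl carbonate
Conditions: ClCO2Me, pyridine, CH2Cl2, 0 °C
Reagents that add atoms: methyl chloroformate, COC(=O)Cl
Why: Acylation of the primary alcohol gives the linear carbonate, the usual electrophile for branched-selective iridium allylic substitution.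

Step 10
Reactants: 9 7'-O-benzyl ring D aldehyde; 13 (E)-3-[3,4-bis(benzyloxy)phenyl]allyl methyl carbonate
Product: 14 branched allyl ether of 9: ring D = 6-benzyloxy-3-formyl-2-hydroxy-4-{(S)-1-[3,4-bis(benzyloxy)phenyl]allyloxy}phenyl
Conditions: [Ir(cod)Cl]2 (4 mol %), (Sa,S,S)-L (8 mol %), TBD (1,5,7-triazabicyclo[4.4.0]dec-5-ene, 10 mol %), 13 (1.5 equiv), THF, rt
Reagents that add atoms: none
Why: Iridium-catalysed asymmetric allylic etherification, in which the cyclometalated iridium–phosphoramidite complex ionises 13 and the phenoxide (formed by the methoxide released) attacks the aryl-substituted allyl terminus, should give the branched ether with C2' fixed by the ligand (S at this stage); the phenol flanked by both the formyl group and the upper unit is too hindered to compete, and any C2' epimer would be a separable diastereomer.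

Step 11
Reactants: 14 branched allyl ether with one free ring D phenol
Product: 15 5',7'-di-O-benzyl aldehyde (ring D = 2,6-bis(benzyloxy)-3-formyl-4-{(S)-1-[3,4-bis(benzyloxy)phenyl]allyloxy}phenyl)
Conditions: BnBr (1.5 equiv), Cs2CO3, DMF, rt
Reagents that add atoms: benzyl bromide, BrCc1ccccc1
Why: Williamson etherification with the more reactive caesium phenoxide should cap the last, hindered and hydrogen-bonded phenol under basic conditions that do not ionise the allylic ether.

Step 12
Reactants: 15 5',7'-di-O-benzyl aldehyde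
Product: 16 ring D styrene bearing the (S)-1-arylallyl ether (ring D = 2,6-bis(benzyloxy)-3-vinyl-4-{(S)-1-[3,4-bis(benzyloxy)phenyl]allyloxy}phenyl)
Conditions: Ph3PCH3Br, KOt-Bu, THF, 0 °C to rt
Reagents that add atoms: methyltriphenylphosphonium bromide, C[P+](c1ccccc1)(c1ccccc1)c1ccccc1.[Br-]
Why: Wittig methylenation with the small, non-stabilised ylide works on 2,6-dialkoxybenzaldehydes and leaves the silyl, benzyl and allyl ethers alone.

Step 13
Reactants: 16 ring D styrene bearing the (S)-1-arylallyl ether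
Product: 17 4→6-linked epicatechin–flav-3-ene dimer (lower unit: (2S)-5,7,3',4'-tetra-O-benzylflav-3-ene joined through C6' to C4β of the 3-O-TBS-tetra-O-benzylepicatechin unit)
Conditions: second-generation Grubbs catalyst (H2IMes)(PCy3)Cl2Ru=CHPh (5 mol %), degassed CH2Cl2 (0.005 M), 40 °C, dark
Reagents that add atoms: none
Why: The ruthenium benzylidene should first exchange with the less hindered vinyl group of the allyl ether, and the new alkylidene then adds across the ring D vinyl group in a [2+2] step; cycloreversion of the ruthenacyclobutane releases the C3'=C4' alkene and a ruthenium methylidene that carries the chain and expels ethene. The closest known reaction type is the ring-closing metathesis of 2-vinylaryl allyl ethers to 2H-chromenes. Ring F closes as a six-membered ring in which both alkene carbons become ring members (C3' from the allyl ether, C4' from the former formyl carbon) while the two terminal CH2 groups leave as ethene. No stereocenter is created, and C2' is a spectator because the benzylic C2'–O1' bond is never ionised under these neutral conditions, so the configuration from step 10 is carried through. The step needs only chemoselectivity among alkenes, which is secured because the two terminal vinyl groups are the only alkenes in 16, and the 4→6 constitution is fixed because the chain hangs on the oxygen para to C6'. High dilution should suppress intermolecular cross-metathesis, and loss of ethene drives the closure.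

Step 14
Reactants: 17 epicatechin–flav-3-ene dimer
Product: 19 2',3'-trans alcohol (lower unit of the catechin type), via alkylborane 18 (not isolated)
Conditions: BH3·THF (3 equiv), THF, 0 °C to rt; H2O, then aq. NaOH, 30% H2O2, 0 °C to rt
Reagents that add atoms: borane–tetrahydrofuran, [BH3-][O+]1CCCC1 (boron in 18 only); hydrogen peroxide, OO
Why: Hydroboration–oxidation should place boron on C3', the carbon made electron-rich by the ring D oxygens, and hydrogen on benzylic C4', from the face anti to ring E (2',3'-trans, with retention in the oxidation); any cis alcohol converges in the next step.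

Step 15
Reactants: 19 2',3'-trans alcohol
Product: 20 3'-ketone (lower unit: tetra-O-benzylflavan-3-one)
Conditions: Dess–Martin periodinane (1.5 equiv), CH2Cl2, 0 °C to rt
Reagents that add atoms: none
Why: Dess–Martin oxidation of the only free alcohol under near-neutral conditions is the known way to flavan-3-ones without enolisation at C2'; the ketone is used at once.

Step 16
Reactants: 20 3'-ketone
Product: 21 2',3'-cis alcohol (lower unit: tetra-O-benzylepicatechin; upper 3-O-TBS)
Conditions: LiBH(s-Bu)3 (2 equiv), THF, −78 °C; then H2O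
Reagents that add atoms: none
Why: The bulky trialkylborohydride should deliver hydride to the carbonyl face opposite ring E, so the new C3' hydroxyl is cis to ring E (3'R), as in the known conversion of benzylated catechin into epicatechin through the 3-ketone.

Step 17
Reactants: 21 2',3'-cis alcohol with 3-O-TBS
Product: 22 octa-O-benzyl-epicatechin-(4β→6)-epicatechin (3,3'-diol)
Conditions: HF·pyridine, pyridine, THF, 0 °C to rt
Reagents that add atoms: none
Why: Fluoride-mediated desilylation buffered with pyridine frees the hindered C3 hydroxyl without touching the benzyl ethers or the interflavan bond.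

Step 18
Reactants: 22 octa-O-benzyl procyanidin B-5; 23 3,4,5-tris(benzyloxy)benzoic acid
Product: 24 tetradeca-O-benzyl procyanidin B-5 3,3'-di-O-gallate
Conditions: 23 (3 equiv), DCC (3 equiv), DMAP, CH2Cl2, rt
Reagents that add atoms: none
Why: Steglich esterification through the acylpyridinium ion acylates both secondary 3-hydroxyls with retention, as in the galloylation of benzylated flavan-3-ols.

Step 19
Reactants: 24 tetradeca-O-benzyl procyanidin B-5 3,3'-di-O-gallate
Product: 25 procyanidin B-5 3,3'-di-O-gallate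
Conditions: H2 (1 atm), Pd(OH)2/C, THF/MeOH/H2O, rt
Reagents that add atoms: none
Why: Hydrogenolysis removes all fourteen benzyl ethers under neutral conditions that should leave the gallate esters, the benzylic C2–O bonds and the C4–C6' bond intact.

**Compound list**

1 | (−)-epicatechin | O[C@@H]1Cc2c(O)cc(O)cc2O[C@@H]1c1ccc(O)c(O)c1 | starting material
2 | 5,7,3',4'-tetra-O-benzyl-(−)-epicatechin | O[C@@H]1Cc2c(OCc3ccccc3)cc(OCc3ccccc3)cc2O[C@@H]1c1ccc(OCc2ccccc2)c(OCc2ccccc2)c1 | intermediate
3 | 4β-(2-ethoxyethoxy)-5,7,3',4'-tetra-O-benzylepicatechin (2,3-cis, 3,4-trans) | O[C@@H]1[C@@H](OCCOCC)c2c(OCc3ccccc3)cc(OCc3ccccc3)cc2O[C@@H]1c1ccc(OCc2ccccc2)c(OCc2ccccc2)c1 | intermediate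
4 | 3-O-TBS-4β-(2-ethoxyethoxy)-5,7,3',4'-tetra-O-benzylepicatechin | CC(C)(C)[Si](C)(C)O[C@@H]1[C@@H](OCCOCC)c2c(OCc3ccccc3)cc(OCc3ccccc3)cc2O[C@@H]1c1ccc(OCc2ccccc2)c(OCc2ccccc2)c1 | intermediate
5 | phloroglucinol | Oc1cc(O)cc(O)c1 | starting material
6 | 3-O-TBS-5,7,3',4'-tetra-O-benzylepicatechin-(4β→2)-phloroglucinol | CC(C)(C)[Si](C)(C)O[C@@H]1[C@@H](c4c(O)cc(O)cc4O)c2c(OCc3ccccc3)cc(OCc3ccccc3)cc2O[C@@H]1c1ccc(OCc2ccccc2)c(OCc2ccccc2)c1 | intermediate
7 | ring D N,N-dimethyliminium chloride of 6 (CH=NMe2+ at the future C4a') | CC(C)(C)[Si](C)(C)O[C@@H]1[C@@H](c4c(O)cc(O)c(C=[N+](C)C)c4O)c2c(OCc3ccccc3)cc(OCc3ccccc3)cc2O[C@@H]1c1ccc(OCc2ccccc2)c(OCc2ccccc2)c1.[Cl-] | intermediate (not isolated)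
8 | ring D aldehyde: 4β-(3-formyl-2,4,6-trihydroxyphenyl)-3-O-TBS-tetra-O-benzylepicatechin | CC(C)(C)[Si](C)(C)O[C@@H]1[C@@H](c4c(O)cc(O)c(C=O)c4O)c2c(OCc3ccccc3)cc(OCc3ccccc3)cc2O[C@@H]1c1ccc(OCc2ccccc2)c(OCc2ccccc2)c1 | intermediate
9 | 4β-[6-(benzyloxy)-3-formyl-2,4-dihydroxyphenyl]-3-O-TBS-tetra-O-benzylepicatechin (benzyl on the oxygen para to CHO, the future O7') | CC(C)(C)[Si](C)(C)O[C@@H]1[C@@H](c4c(OCc5ccccc5)cc(O)c(C=O)c4O)c2c(OCc3ccccc3)cc(OCc3ccccc3)cc2O[C@@H]1c1ccc(OCc2ccccc2)c(OCc2ccccc2)c1 | intermediate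
10 | 3,4-bis(benzyloxy)benzaldehyde | O=Cc1ccc(OCc2ccccc2)c(OCc2ccccc2)c1 | starting material
11 | ethyl (E)-3-[3,4-bis(benzyloxy)phenyl]prop-2-enoate | CCOC(=O)/C=C/c1ccc(OCc2ccccc2)c(OCc2ccccc2)c1 | intermediate
12 | (E)-3-[3,4-bis(benzyloxy)phenyl]prop-2-en-1-ol | OC/C=C/c1ccc(OCc2ccccc2)c(OCc2ccccc2)c1 | intermediate
13 | (E)-3-[3,4-bis(benzyloxy)phenyl]allyl methyl carbonate | COC(=O)OC/C=C/c1ccc(OCc2ccccc2)c(OCc2ccccc2)c1 | intermediate
14 | 4β-{6-(benzyloxy)-3-formyl-2-hydroxy-4-[(S)-1-(3,4-bis(benzyloxy)phenyl)allyloxy]phenyl}-3-O-TBS-tetra-O-benzylepicatechin | CC(C)(C)[Si](C)(C)O[C@@H]1[C@@H](c4c(OCc5ccccc5)cc(O[C@H](c5ccc(OCc6ccccc6)c(OCc6ccccc6)c5)C=C)c(C=O)c4O)c2c(OCc3ccccc3)cc(OCc3ccccc3)cc2O[C@@H]1c1ccc(OCc2ccccc2)c(OCc2ccccc2)c1 | intermediate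
15 | 4β-{2,6-bis(benzyloxy)-3-formyl-4-[(S)-1-(3,4-bis(benzyloxy)phenyl)allyloxy]phenyl}-3-O-TBS-tetra-O-benzylepicatechin | CC(C)(C)[Si](C)(C)O[C@@H]1[C@@H](c4c(OCc5ccccc5)cc(O[C@H](c5ccc(OCc6ccccc6)c(OCc6ccccc6)c5)C=C)c(C=O)c4OCc5ccccc5)c2c(OCc3ccccc3)cc(OCc3ccccc3)cc2O[C@@H]1c1ccc(OCc2ccccc2)c(OCc2ccccc2)c1 | intermediate
16 | 4β-{2,6-bis(benzyloxy)-3-vinyl-4-[(S)-1-(3,4-bis(benzyloxy)phenyl)allyloxy]phenyl}-3-O-TBS-tetra-O-benzylepicatechin (metathesis precursor) | CC(C)(C)[Si](C)(C)O[C@@H]1[C@@H](c4c(OCc5ccccc5)cc(O[C@H](c5ccc(OCc6ccccc6)c(OCc6ccccc6)c5)C=C)c(C=C)c4OCc5ccccc5)c2c(OCc3ccccc3)cc(OCc3ccccc3)cc2O[C@@H]1c1ccc(OCc2ccccc2)c(OCc2ccccc2)c1 | intermediate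
17 | 3-O-TBS-tetra-O-benzylepicatechin-(4β→6)-(2S)-5,7,3',4'-tetra-O-benzylflav-3-ene (metathesis product) | CC(C)(C)[Si](C)(C)O[C@@H]1[C@@H](c4c(OCc5ccccc5)cc5c(c4OCc6ccccc6)C=C[C@@H](c6ccc(OCc7ccccc7)c(OCc7ccccc7)c6)O5)c2c(OCc3ccccc3)cc(OCc3ccccc3)cc2O[C@@H]1c1ccc(OCc2ccccc2)c(OCc2ccccc2)c1 | intermediate
18 | C3'-alkylborane of 17 (boron trans to ring E) | CC(C)(C)[Si](C)(C)O[C@@H]1[C@@H](c4c(OCc5ccccc5)cc5c(c4OCc6ccccc6)C[C@H](B)[C@@H](c6ccc(OCc7ccccc7)c(OCc7ccccc7)c6)O5)c2c(OCc3ccccc3)cc(OCc3ccccc3)cc2O[C@@H]1c1ccc(OCc2ccccc2)c(OCc2ccccc2)c1 | intermediate (not isolated)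
19 | 3-O-TBS-tetra-O-benzylepicatechin-(4β→6)-tetra-O-benzylcatechin (2',3'-trans alcohol) | CC(C)(C)[Si](C)(C)O[C@@H]1[C@@H](c4c(OCc5ccccc5)cc5c(c4OCc6ccccc6)C[C@H](O)[C@@H](c6ccc(OCc7ccccc7)c(OCc7ccccc7)c6)O5)c2c(OCc3ccccc3)cc(OCc3ccccc3)cc2O[C@@H]1c1ccc(OCc2ccccc2)c(OCc2ccccc2)c1 | intermediate
20 | 3-O-TBS-tetra-O-benzylepicatechin-(4β→6)-(2R)-tetra-O-benzylflavan-3-one | CC(C)(C)[Si](C)(C)O[C@@H]1[C@@H](c4c(OCc5ccccc5)cc5c(c4OCc6ccccc6)CC(=O)[C@@H](c6ccc(OCc7ccccc7)c(OCc7ccccc7)c6)O5)c2c(OCc3ccccc3)cc(OCc3ccccc3)cc2O[C@@H]1c1ccc(OCc2ccccc2)c(OCc2ccccc2)c1 | intermediate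
21 | 3-O-TBS-tetra-O-benzylepicatechin-(4β→6)-tetra-O-benzylepicatechin (2',3'-cis alcohol) | CC(C)(C)[Si](C)(C)O[C@@H]1[C@@H](c4c(OCc5ccccc5)cc5c(c4OCc6ccccc6)C[C@@H](O)[C@@H](c6ccc(OCc7ccccc7)c(OCc7ccccc7)c6)O5)c2c(OCc3ccccc3)cc(OCc3ccccc3)cc2O[C@@H]1c1ccc(OCc2ccccc2)c(OCc2ccccc2)c1 | intermediate
22 | octa-O-benzyl-epicatechin-(4β→6)-epicatechin (3,3'-diol) | O[C@@H]1[C@@H](c4c(OCc5ccccc5)cc5c(c4OCc6ccccc6)C[C@@H](O)[C@@H](c6ccc(OCc7ccccc7)c(OCc7ccccc7)c6)O5)c2c(OCc3ccccc3)cc(OCc3ccccc3)cc2O[C@@H]1c1ccc(OCc2ccccc2)c(OCc2ccccc2)c1 | intermediate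
23 | 3,4,5-tris(benzyloxy)benzoic acid | OC(=O)c1cc(OCc2ccccc2)c(OCc2ccccc2)c(OCc2ccccc2)c1 | starting material
24 | tetradeca-O-benzyl procyanidin B-5 3,3'-di-O-gallate | O=C(O[C@@H]1[C@@H](c4c(OCc5ccccc5)cc5c(c4OCc6ccccc6)C[C@@H](OC(=O)c6cc(OCc7ccccc7)c(OCc7ccccc7)c(OCc7ccccc7)c6)[C@@H](c6ccc(OCc7ccccc7)c(OCc7ccccc7)c6)O5)c2c(OCc3ccccc3)cc(OCc3ccccc3)cc2O[C@@H]1c1ccc(OCc2ccccc2)c(OCc2ccccc2)c1)c1cc(OCc2ccccc2)c(OCc2ccccc2)c(OCc2ccccc2)c1 | intermediate
25 | procyanidin B-5 3,3'-di-O-gallate | O=C(O[C@@H]1[C@@H](c2c(O)cc3c(c2O)C[C@@H](OC(=O)c2cc(O)c(O)c(O)c2)[C@@H](c2ccc(O)c(O)c2)O3)c2c(O)cc(O)cc2O[C@@H]1c1ccc(O)c(O)c1)c1cc(O)c(O)c(O)c1 | target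

**Step count and risks**

Total step count: 19. Longest linear sequence: 16 steps (steps 1–6 and 10–19, from 1 to 25); the carbonate branch (steps 7–9) adds 3.

The three steps most likely to fail:

Step 10. The iridium-catalysed etherification may suffer from poor discrimination between the two ortho phenols, from carbon allylation of ring D, or from re-ionisation of the electron-rich 1-arylallyl ether on the metal, which would erode the branched-to-linear ratio and the C2' configuration. The fallback sets out from 9 and 10 and returns at 14, and it moves the C2'–O1' bond formation to the propargylic oxidation level. Ethynylmagnesium bromide would add to aldehyde 10 to give racemic 1-[3,4-bis(benzyloxy)phenyl]prop-2-yn-1-ol F2, which Ac2O and pyridine convert into racemic 1-[3,4-bis(benzyloxy)phenyl]prop-2-ynyl acetate F3. Copper-catalysed enantioselective propargylic etherification (CuOTf·1/2C6H6, a chiral 2,6-bis(oxazolinyl)pyridine ligand, i-Pr2NEt, MeOH) would then join F3 to the less hindered phenol of 9 through a copper allenylidene, converging both enantiomers of F3 on the (S)-propargyl aryl ether F4. Semihydrogenation of the terminal alkyne of F4 over Pd/CaCO3 poisoned with Pb(OAc)2 and quinoline would give 14.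

Step 6. Mono-benzylation may fail through incomplete discrimination between the hydroxyl para to the formyl group, which is flanked by the bulky upper unit, and the unhindered ortho hydroxyl, leading to mixed mono- and bis-ethers. The fallback sets out from 4 and returns at 9, bypassing steps 4 to 6, by bringing the formyl group and the benzyl ether in with the nucleophile. Commercial 2,4,6-trihydroxybenzaldehyde would be mono-benzylated (BnBr, KHCO3, DMF) to 4-(benzyloxy)-2,6-dihydroxybenzaldehyde F1, whose isomers can be removed at the stage of a small molecule. F1 is mirror-symmetric, so its two free ring carbons are equivalent, and Friedel–Crafts alkylation of excess F1 by the C4 cation from 4 (TMSOTf, THF/CH2Cl2) should give 9 as the only constitution. The price is a less nucleophilic partner, to be offset by a larger excess and slow addition of 4.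

Step 13. The ring closure may stall because the ruthenium alkylidene engages the doubly ortho-substituted ring D styrene slowly, which lets ruthenium hydride isomerisation of the allyl ether or intermolecular cross-metathesis take over. The fallback sets out from 15 and returns at 17 and uses a relay tether. Wittig reaction of 15 with the ylide from hex-5-enyltriphenylphosphonium bromide and KOt-Bu would give the relay diene F5, in which the formyl group has become a (Z)-hepta-1,6-dienyl group. The second-generation Grubbs catalyst would load on the unhindered terminal alkene of the tether and expel cyclopentene, which places the ruthenium alkylidene directly on the hindered benzylic carbon (the future C4'). Closure onto the allyl ether vinyl group then gives 17.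

**Further compounds**

F1 | step 6 | 4-(benzyloxy)-2,6-dihydroxybenzaldehyde | O=Cc1c(O)cc(OCc2ccccc2)cc1O
F2 | step 10 | racemic 1-[3,4-bis(benzyloxy)phenyl]prop-2-yn-1-ol | OC(C#C)c1ccc(OCc2ccccc2)c(OCc2ccccc2)c1
F3 | step 10 | racemic 1-[3,4-bis(benzyloxy)phenyl]prop-2-ynyl acetate | CC(=O)OC(C#C)c1ccc(OCc2ccccc2)c(OCc2ccccc2)c1
F4 | step 10 | 4β-{6-(benzyloxy)-3-formyl-2-hydroxy-4-[(S)-1-(3,4-bis(benzyloxy)phenyl)prop-2-ynyloxy]phenyl}-3-O-TBS-tetra-O-benzylepicatechin | CC(C)(C)[Si](C)(C)O[C@@H]1[C@@H](c4c(OCc5ccccc5)cc(O[C@H](c5ccc(OCc6ccccc6)c(OCc6ccccc6)c5)C#C)c(C=O)c4O)c2c(OCc3ccccc3)cc(OCc3ccccc3)cc2O[C@@H]1c1ccc(OCc2ccccc2)c(OCc2ccccc2)c1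
F5 | step 13 | relay diene: analogue of 16 with a (Z)-hepta-1,6-dienyl group in place of the ring D vinyl group | CC(C)(C)[Si](C)(C)O[C@@H]1[C@@H](c4c(OCc5ccccc5)cc(O[C@H](c5ccc(OCc6ccccc6)c(OCc6ccccc6)c5)C=C)c(/C=C\CCCC=C)c4OCc5ccccc5)c2c(OCc3ccccc3)cc(OCc3ccccc3)cc2O[C@@H]1c1ccc(OCc2ccccc2)c(OCc2ccccc2)c1
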